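**Retrosynthetic overview**
1. Target 6 is the formal C3–O7′ dehydro-dimer of scopoletin; the key disconnection is the C3–O bond of the aryl vinyl ether that joins the two coumarin units.
2. This gives a C3 electrophile, 7-O-benzyl-3-bromoscopoletin 4, and scopoletin 1 itself as the phenol nucleophile, joined by a new Pd-catalysed C–O coupling.
3. Bromide 4 comes from scopoletin by O-benzylation and C3 bromination (Br2 addition, then dehydrobromination); the last step is debenzylation.
4. No ring is built: both benzopyranone bicycles are bought as scopoletin. Order of events: protect, brominate, C–O couple, deprotect.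

Assumption: the target has no stereogenic element, so the "single enantiomer" is the achiral compound itself and no asymmetric step is needed; simple salts (phenoxides, ammonium salts) and catalyst-bound species are not numbered as intermediates.

Step 1
Reactants: 1 scopoletin (7-hydroxy-6-methoxy-2H-chromen-2-one)
Product: 2 7-(benzyloxy)-6-methoxy-2H-chromen-2-one
Conditions: BnBr (1.2 equiv), K2CO3 (1.5 equiv), DMF, rt
Reagents that add atoms: benzyl bromide, BrCc1ccccc1
Why: Williamson ether synthesis – the acidic 7-OH is the only nucleophilic site and its phenoxide displaces bromide from benzyl bromide (SN2) under conditions that leave the lactone untouched.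

Step 2
Reactants: 2 7-(benzyloxy)-6-methoxy-2H-chromen-2-one
Product: 4 7-(benzyloxy)-3-bromo-6-methoxy-2H-chromen-2-one, via trans-3,4-dibromide 3 (not isolated)
Conditions: Br2 (1.05 equiv), CH2Cl2, 0 °C; then Et3N (2 equiv), 0 °C to rt
Reagents that add atoms: bromine, BrBr
Why: Electrophilic bromine addition–dehydrobromination, the standard route to 3-bromocoumarins – bromine enters at C3 because the C4 cation is benzylic and para-stabilised by the 7-benzyloxy group, anti addition gives the racemic trans-dibromide, and Et3N removes the acidic C3–H with loss of the benzylic C4 bromide, which erases the two transient stereocentres.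

Step 3
Reactants: 4 7-(benzyloxy)-3-bromo-6-methoxy-2H-chromen-2-one; 1 scopoletin (1.3 equiv)
Product: 5 7-(benzyloxy)-6-methoxy-3-[(6-methoxy-2-oxo-2H-chromen-7-yl)oxy]-2H-chromen-2-one
Conditions: tBuBrettPhos Pd G3 (5 mol %), K3PO4 (2 equiv), 4 Å MS, toluene/1,4-dioxane 4:1, 90 °C
Reagents that add atoms: none
Why: Proposed new method: Pd(0)/bulky biarylphosphine-catalysed C(sp2)–O cross-coupling at C3 of a 3-bromocoumarin (an α-bromo-α,β-unsaturated lactone) with a hydroxycoumarin as the phenol partner, which forges the 3–O–7′ bicoumarin ether bond directly; oxidative addition into the activated vinylic C3–Br bond fixes the site, K3PO4-generated scopoletin phenoxide replaces bromide on Pd, and C–O reductive elimination is favoured by the electron-poor α-acyl-vinyl ligand and the large tBuBrettPhos, while the weak, poorly soluble base in a non-polar anhydrous medium suppresses lactone opening, ring contraction to a benzofuran and cine-substitution through 1,4-addition at C4; the closest known reaction type is the Buchwald–Hartwig diaryl ether synthesis, together with the established Pd-catalysed C–N couplings of 3-bromocoumarins.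

Step 4
Reactants: 5 7-(benzyloxy)-6-methoxy-3-[(6-methoxy-2-oxo-2H-chromen-7-yl)oxy]-2H-chromen-2-one
Product: 6 7-hydroxy-6-methoxy-3-[(6-methoxy-2-oxo-2H-chromen-7-yl)oxy]-2H-chromen-2-one (target, CNP0312919.0)
Conditions: H2 (1 atm), 10% Pd/C, THF/EtOAc, rt, stopped at full conversion of 5
Reagents that add atoms: none
Why: Catalytic hydrogenolysis of the aryl benzyl ether – cleavage of the benzylic C–O bond is much faster than hydrogenation of the conjugated coumarin C3=C4 bonds (that of ring A is also a trisubstituted enol ether), so both lactones, the aryl vinyl ether and the methyl ethers survive.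

**Compound list**
1 | scopoletin (7-hydroxy-6-methoxy-2H-chromen-2-one) | COc1cc2ccc(=O)oc2cc1O | starting material
2 | 7-(benzyloxy)-6-methoxy-2H-chromen-2-one | COc1cc2ccc(=O)oc2cc1OCc1ccccc1 | intermediate
3 | trans-7-(benzyloxy)-3,4-dibromo-6-methoxy-3,4-dihydro-2H-chromen-2-one (racemic, 3R*,4R*; the 3R,4R enantiomer is drawn; not isolated) | O=C1Oc2cc(OCc3ccccc3)c(OC)cc2[C@@H](Br)[C@@H]1Br | intermediate
4 | 7-(benzyloxy)-3-bromo-6-methoxy-2H-chromen-2-one | COc1cc2cc(Br)c(=O)oc2cc1OCc1ccccc1 | intermediate
5 | 7-(benzyloxy)-6-methoxy-3-[(6-methoxy-2-oxo-2H-chromen-7-yl)oxy]-2H-chromen-2-one | COc1cc2cc(Oc3cc4oc(=O)ccc4cc3OC)c(=O)oc2cc1OCc1ccccc1 | intermediate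
6 | 7-hydroxy-6-methoxy-3-[(6-methoxy-2-oxo-2H-chromen-7-yl)oxy]-2H-chromen-2-one (achiral) | COc1cc2cc(Oc3cc4oc(=O)ccc4cc3OC)c(=O)oc2cc1O | target

Total step count: 4.
Longest linear sequence: 4 steps (1 → 2 → 4 → 5 → 6); scopoletin 1 enters a second time as the coupling partner in step 3.

**Steps most likely to fail** (most to least likely: step 3, step 4, step 2), each with its fallback:

The new C–O coupling (step 3) carries the highest risk. C–O reductive elimination may be slow with the weakly nucleophilic, ortho-methoxylated phenoxide, and hydrodebromination or base-induced degradation of 4 may compete. The fallback uses known chemistry, a Perkin–Oglialoro ring synthesis that needs no cross-coupling; it sets out from 1 and comes back to the route at 6. Scopoletin 1 is O-alkylated with tert-butyl bromoacetate (K2CO3, acetone, reflux) to tert-butyl 2-[(6-methoxy-2-oxo-2H-chromen-7-yl)oxy]acetate F1. TFA in CH2Cl2 converts this into 2-[(6-methoxy-2-oxo-2H-chromen-7-yl)oxy]acetic acid F2. Heating F2 with commercial 2,4-dihydroxy-5-methoxybenzaldehyde in Ac2O/Et3N (120 °C) builds ring A around the ether oxygen already in place, by O-acylation of the salicylaldehyde and intramolecular aldol condensation. This gives 6-methoxy-3-[(6-methoxy-2-oxo-2H-chromen-7-yl)oxy]-2-oxo-2H-chromen-7-yl acetate F3. Mild methanolysis of the aryl acetate (cat. HCl, MeOH/THF, rt) then gives 6 without passing through 4 or 5.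

The C3 bromination (step 2) may suffer from nuclear bromination at C8 or C5 of the electron-rich arene, or from acid damage to the benzyl ether. The fallback changes the protecting-group strategy so that the arene is deactivated while the bromine is introduced; it sets out from 1 and comes back to the route at 4. Scopoletin 1 is acetylated (Ac2O, pyridine) to 6-methoxy-2-oxo-2H-chromen-7-yl acetate F4. The acyloxy group no longer activates the benzo ring, while Br2 (CHCl3, rt) still adds across the pyranone C3=C4 bond as it does with coumarin itself. This gives trans-3,4-dibromo-6-methoxy-2-oxo-3,4-dihydro-2H-chromen-7-yl acetate F5 (not isolated), and Et3N then gives 3-bromo-6-methoxy-2-oxo-2H-chromen-7-yl acetate F6. Acid methanolysis (cat. HCl, MeOH, rt) frees 3-bromo-7-hydroxy-6-methoxy-2H-chromen-2-one F7, and benzylation under the conditions of step 1 delivers 4.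

The final debenzylation (step 4) may over-reduce the unsubstituted C3′=C4′ bond of the second coumarin unit, or stall through catalyst poisoning. The fallback replaces the benzyl ether by an acid-labile acetal, so that the last step is no longer a reduction; it sets out from 1 and comes back to the route at 6. Scopoletin 1 is taken, exactly as in the fallback to step 2, to 3-bromo-7-hydroxy-6-methoxy-2H-chromen-2-one F7. This is capped with MOMCl/iPr2NEt (CH2Cl2) as 3-bromo-6-methoxy-7-(methoxymethoxy)-2H-chromen-2-one F8. Coupling of F8 with 1 under the conditions of step 3 gives 6-methoxy-7-(methoxymethoxy)-3-[(6-methoxy-2-oxo-2H-chromen-7-yl)oxy]-2H-chromen-2-one F9, and the acetal is removed with HCl in MeOH/THF (40 °C) to give 6.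

**Further compounds**
F1 | step 3 | tert-butyl 2-[(6-methoxy-2-oxo-2H-chromen-7-yl)oxy]acetate | COc1cc2ccc(=O)oc2cc1OCC(=O)OC(C)(C)C
F2 | step 3 | 2-[(6-methoxy-2-oxo-2H-chromen-7-yl)oxy]acetic acid | COc1cc2ccc(=O)oc2cc1OCC(=O)O
F3 | step 3 | 6-methoxy-3-[(6-methoxy-2-oxo-2H-chromen-7-yl)oxy]-2-oxo-2H-chromen-7-yl acetate | COc1cc2cc(Oc3cc4oc(=O)ccc4cc3OC)c(=O)oc2cc1OC(C)=O
F4 | step 2 | 6-methoxy-2-oxo-2H-chromen-7-yl acetate | COc1cc2ccc(=O)oc2cc1OC(C)=O
F5 | step 2 | trans-3,4-dibromo-6-methoxy-2-oxo-3,4-dihydro-2H-chromen-7-yl acetate (racemic, 3R*,4R*; one enantiomer drawn) | O=C1Oc2cc(OC(C)=O)c(OC)cc2[C@@H](Br)[C@@H]1Br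
F6 | step 2 | 3-bromo-6-methoxy-2-oxo-2H-chromen-7-yl acetate | COc1cc2cc(Br)c(=O)oc2cc1OC(C)=O
F7 | step 2 | 3-bromo-7-hydroxy-6-methoxy-2H-chromen-2-one | COc1cc2cc(Br)c(=O)oc2cc1O
F8 | step 4 | 3-bromo-6-methoxy-7-(methoxymethoxy)-2H-chromen-2-one | COCOc1cc2oc(=O)c(Br)cc2cc1OC
F9 | step 4 | 6-methoxy-7-(methoxymethoxy)-3-[(6-methoxy-2-oxo-2H-chromen-7-yl)oxy]-2H-chromen-2-one | COCOc1cc2oc(=O)c(Oc3cc4oc(=O)ccc4cc3OC)cc2cc1OC
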